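At early times in the flask called spring I compare how quickly each species would go at the charge; the other flasks differ from spring in their starting material.

| flask | starting material | partner | base | time |
|---|---|---|---|---|
| spring | 0.50 M | 0.585 M | 9.00 mM | 4.0 h |
| midnight | 0.60 M | 0.585 M | 9.00 mM | 4.0 h |
| dusk | 1.0 M | 0.585 M | 9.00 mM | 4.0 h |
| dawn | 1.5 M | 0.585 M | 9.00 mM | 4.0 h |

    2 starting material → homo dimer (k1 = 0.00462 M⁻¹ min⁻¹)
    starting material + partner + by-product → target + 2 by-product (k2 = 0.158 M⁻² min⁻¹)
    base + by-product ⇌ salt, settled at all times (K3 = 40800 M⁻¹)
    starting material + partner → target + by-product (k4 = 0.00331 M⁻¹ min⁻¹)
    partner → decomposed reagent (k5 = 0.0203 min⁻¹)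
    starting material + target → side product (k6 = 0.358 M⁻¹ min⁻¹)

- percentages count the starting material that a species holds: one homo dimer or side product counts as two
- for a step with 2 of a species take k times the square, and two of it per event
- a step back or a flat step of under half a percent of the largest counts as no turn
- "hardly changes" means that all values lie within two and a half points (for a concentration: within two and a half percent of the largest)
- run time (spring): 4.0 h

1. [target] at the end for spring, midnight, dusk, dawn, in this order
2. how that number moves from the first to the last of them (falls, then rises / falls all the way / rises all the way / rises, then falls / hardly changes)

| Spring, others as charged | Half-life |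
|---|---|
| target, eaten by starting material | 0.065 h |
| partner, decaying | 0.57 h |
| starting material, on the plain route with partner | 6.0 h |

I read from the bottom. In spring the plain route has a half-life longer than the run of 4.0 h, so it makes target slowly.

The middle row is shorter than the run, so decay by itself leaves 0.00766 of the partner charge at the end in spring. The routes to target take partner as well, one part to 12 of decay just after the start, so this fraction is a high figure for the partner left.

The top row is shorter still, so spring's target cannot pile up and sits in a quasi-steady state, eaten as fast as it is made. Starting material stands in both rates and cancels. Target over partner, both as fractions of the partner charge, is therefore the plain constant plus the by-product-assisted constant times by-product, all over the eating constant. The partner falls meanwhile and target trails it: the ratio stands above this by the eating rate over the eating rate less the partner's fall rate.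

The by-product concentration at which the assisted route matches the plain one is 0.0209 M, the crossover level. The ratio is thus 0.00925 times one plus by-product over crossover.

For spring, partner splits 12 to one towards decay at the start, and base takes its charge of by-product, so I expect 0.0351 M of by-product. That gives a ratio of 0.0247, and with the decay figure above, 1.11 × 10⁻⁴ M of target in spring. This figure holds the partner too high and leaves the trail out, which pulls the other way, so I take it as a rough size. For richer flasks the ratio should rise while the partner left falls, and I cannot weigh these two by hand.

The forecast gives 1.300 × 10⁻⁴ M, 1.100 × 10⁻⁴ M, 7.300 × 10⁻⁵ M and 4.800 × 10⁻⁵ M, a row that falls all the way, holding that “More starting material uses up the partner faster and destroys the target faster”; its spring value is above mine.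

The flasks end at 1.10 × 10⁻⁴ M, 1.10 × 10⁻⁴ M, 7.27 × 10⁻⁵ M and 2.25 × 10⁻⁵ M, so the row falls all the way. At the end of dawn, starting material stands at 18% of its charge, partner at 0.0250% of its charge and by-product at 0.220 M. That by-product is 10.5 crossover levels, so the ratio for dawn is 0.106. Dawn's eating rate is 0.0970 min⁻¹ and its partner falls at 0.0306 min⁻¹, so the trailing ratio times the partner left gives 2.27 × 10⁻⁵ M of target, beside the 2.25 × 10⁻⁵ M that dawn holds.

The numbers of this flask were set for the occasion; the result is computed.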